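This flask is slow: Sunday's run, with more second catalyst than Tuesday's, still held 67.0 % of its starting material at 12.0 h. Midnight, winter and spring are one recipe stopped at different times, and I wanted to know what each would hold.

in all of them: starting material 2.2 M; gas 200 mM (held); free catalyst 120 mM; impurity 110 mM

| run | second catalyst | remark | time |
|---|---|---|---|
| Tuesday's | 160 mM | run made earlier |  |
| Sunday's | 660 mM | run made earlier |  |
| midnight | 330 mM |  | 20 h |
| winter | 330 mM |  | 60 h |
| spring | 330 mM |  | 180 h |

| run | time / h | starting material / % | product / % | open intermediate / % |
|---|---|---|---|---|
| Tuesday's | 2.50 | 93.7 | 0 | 6.7 |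
| Tuesday's | 5.00 | 85.5 | 1.8 | 16.0 |
| Tuesday's | 8.00 | 75.7 | 1.9 | 21.8 |
| Tuesday's | 10.0 | 71.5 | 1.4 | 25.4 |
| Tuesday's | 12.0 | 66.1 | 2.4 | 29.0 |
| Sunday's | 1.00 | 95.8 | 1.4 | 2.7 |
| Sunday's | 3.00 | 91.0 | 3.4 | 8.0 |
| Sunday's | 6.00 | 81.7 | 7.3 | 10.8 |
| Sunday's | 8.00 | 77.1 | 10.8 | 13.0 |
| Sunday's | 12.0 | 67.0 | 19.3 | 12.9 |

(scatter of a reading: 1 percentage point)

- the earlier runs were read with a standard deviation of 1 percentage point
- at the start none of the gas is in solution

1. which of these there is most of at the end, counted by the starting material in it, midnight (product / open intermediate / starting material)
2. which of these there is most of at the end, counted by the starting material in it, winter (product / open intermediate / starting material)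
3. which of these there is most of at the end, counted by the starting material in it, spring (product / open intermediate / starting material)
4. amount of the one of these that there is most of at the end, in percent of the starting material charged, midnight
5. amount of the one of these that there is most of at the end, in percent of the starting material charged, winter
6. amount of the one of these that there is most of at the end, in percent of the starting material charged, spring

I went link by link. Starting material stood at 66.1 % and 67.0 % at 12.0 h in the two runs, though their second catalyst differed. So I took its loss as one first-order step at this free catalyst, with constant k_A = 0.0339 h⁻¹. My estimate of what remained was 50.7 % at midnight, 13.1 % at winter and 0.222 % at spring.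

Next came open intermediate going to product. Late in Sunday's run, product rose by 8.5 percentage points in 4.00 h, which gave a first-order constant of 0.164 h⁻¹. Tuesday's run held 29.0 % intermediate but 2.4 % product at 12.0 h. So I supposed that impurity removes second catalyst one for one, and defined the working second catalyst W as the charge of second catalyst minus the charge of impurity: 220 mM in this recipe, where impurity is the limiting reagent of that loss. Sunday's W was 550 mM and Tuesday's 50.0 mM.

Scaling by W gave k_I = 0.0656 h⁻¹. The two steps in series then gave product 23.8 % at midnight and 75.1 % at winter.

The weak link was W itself, so I went round once more. Put back into Tuesday's run, W gives 0.0149 h⁻¹, and with the intermediate's mean taken as half its last reading, product comes to 2.59 % against the reading of 2.4 %. A square law on the charge gives 1.68 %, also within the scatter, so this run could not choose. That law would put winter's product near 65.3 %. I kept W.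

The forecast took a lower constant than mine, 0.05 per hour, and allowed that “the rate goes as its square”. It said starting material at 48 % (41 % to 54 %) for midnight, product at 74 % (60 % to 87 %) for winter, and product at 98.5 % (93 % to 100 %) for spring.

The flasks gave starting material at 51.0 %, product at 75.6 % and product at 99.6 %, so the forecast stands.

    starting material + free catalyst → free catalyst + open intermediate (k = 7.80 × 10⁻⁵ M⁻¹ s⁻¹)
    second catalyst + open intermediate ⇌ catalyst intermediate (K = 0.160 M⁻¹, k = 9.90 × 10⁻⁵ M⁻¹ s⁻¹)
    coupling partner + catalyst intermediate → second catalyst + product (k = 0.0280 M⁻¹ s⁻¹)
    second catalyst + impurity → spent catalyst (k = 0.0340 M⁻¹ s⁻¹)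
    gas ⇌ coupling partner, rate k5*(csat - [coupling partner]) (kL = 2.80 × 10⁻⁴ s⁻¹)

Midnight was far from rest: left until 200 h, its starting material goes from 51.0 % to 0.118 % and its product from 24.2 % to 99.8 %. Spring has little left to change, with product at 99.6 % at 180 h and 100 % at 1800 h. At 200 h midnight's second catalyst stands at 66.7 % of its charge and spent catalyst at 33.3 %, while W is 66.7 % of that charge.

Take spring's recipe with 0.083 M of second catalyst. W comes to −27.0 mM, so I expected no working second catalyst, impurity left at 24.5 % of its charge, and 0.222 % starting material, with the rest held as open intermediate. That flask gives open intermediate at 99.8 %, product 0 %, impurity 25 % and starting material 0.232 %.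

(The data were computed on assumed constants; the scatter is artificial.)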